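Oak held twice the free enzyme of cedar and lost its starting material twice as fast, so I worked with the fraction left and not with the fraction made.

| flask | starting material | second substrate | free enzyme | remark | time |
|---|---|---|---|---|---|
| cedar | 0.050 M | 0.090 M | 5 µM | run made earlier |  |
| larch | 0.050 M | 0.090 M | 2.5 µM | run made earlier |  |
| oak | 0.050 M | 0.090 M | 10 µM | run made earlier |  |
| ash | 0.050 M | 0.045 M | 5 µM | run made earlier |  |
| spring | 0.050 M (fed, over 2.0 min) | 0.0900 M | 5.0 µM | all else is in the flask from the start; the feed brings no volume worth counting | 3.0 min |
| noon | 0.050 M | 0.0900 M (fed, over 2.0 min) | 5.0 µM | all else is in the flask from the start; the feed brings no volume worth counting | 3.0 min |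
| winter | 0.050 M | 0.0900 M | 5.0 µM | everything together at the start | 3.0 min |
| dusk | 0.050 M | 0.0900 M (in portions, 4, over 2.0 min) | 5.0 µM | first portion at the start, last at 2.0 min | 3.0 min |

cedar run (percent of the starting material charged)

| time / s | target / % | starting material / % |
|---|---|---|
| 10.0 | 5.3 | 94.4 |
| 25.0 | 11.9 | 87.7 |
| 50.0 | 24.5 | 76.1 |
| 80.0 | 37.1 | 63.3 |
| 120 | 52.4 | 47.3 |

larch run (percent of the starting material charged)

| time / min | target / % | starting material / % |
|---|---|---|
| 0.200 | 4.8 | 96.3 |
| 0.333 | 4.7 | 94.7 |
| 0.667 | 10.6 | 91.9 |
| 1.33 | 21.7 | 79.6 |
| 2.50 | 35.4 | 64.0 |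

oak run (percent of the starting material charged)

| time / min | target / % | starting material / % |
|---|---|---|
| 0.500 | 27.7 | 71.3 |
| 1.00 | 51.7 | 47.9 |
| 1.33 | 64.1 | 35.3 |
| 2.00 | 77.6 | 21.0 |
| 2.50 | 83.6 | 15.2 |

ash run (percent of the starting material charged)

| time / min | target / % | starting material / % |
|---|---|---|
| 0.200 | 3.5 | 96.3 |
| 0.333 | 9.2 | 92.1 |
| 0.667 | 15.2 | 84.4 |
| 1.33 | 28.2 | 72.4 |
| 2.50 | 42.9 | 56.3 |

(each reading ± 1 percentage point)



- the flask with the highest amount of target, in percent of the starting material charged ("all alike" if they lie within 1.5 percentage points) (spring / noon / winter / dusk / all alike)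
- final target, as a percentage of the starting material charged, in spring
- final target, as a percentage of the starting material charged, in noon
- final target, as a percentage of the starting material charged, in winter
- final target, as a percentage of the starting material charged, in dusk

The tables pair two columns: in cedar's last row, target 52.4% and starting material 47.3% sum close to the charge, so what was left told me what was made. From that row I read 0.374 min⁻¹ for the clearance, minus the natural logarithm of the fraction left divided by the time, a pseudo-first-order constant at 5 µM of free enzyme.

Larch's last row, with half the enzyme, gave about half that clearance. Ash's last row, with the same enzyme but half the second substrate, gave 0.230 min⁻¹, less than cedar. So I read an order of 0.704 in second substrate, a reading that carries the scatter.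

My own reckoning followed. Winter should keep 32.5% of its starting material. In spring each slice of feed decays from the moment it enters, so the average slice should leave 48.4% at the end, which means 51.6% target.

The forecast named winter, with spring 53%, noon 57%, winter 68% and dusk 58%, saying “No substrate inhibition is evident, so batch wins”. My spring figure stood lower than its figure.

The flasks gave spring 45.7%, noon 57.7%, winter 68.3% and dusk 58.4%, so winter led.

    starting material + free enzyme ⇌ first complex (K = 19.1 M⁻¹, k = 1.31 × 10⁵ M⁻¹ s⁻¹)
    second complex → free enzyme + target (k = 93.9 s⁻¹)
    second substrate + loaded enzyme ⇌ second complex (K = 20.0 M⁻¹, k = 2.36 × 10⁵ M⁻¹ s⁻¹)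
    first complex ⇌ loaded enzyme + first product (K = 0.172 M, k = 872 s⁻¹)
    2 free enzyme → spent catalyst (k = 5670 M⁻¹ s⁻¹)

Winter kept 31.7% of its starting material against my 32.5%, but spring kept 54.3% against my 48.4%, and the forecast's spring stood 7.3 percentage points high. At 3.00 min spring held 42.3% of its catalyst as spent catalyst, more than winter's 26.1%. A neighbour of winter took 0.15 M of second substrate, so I scaled the clearance by the order to 0.536 min⁻¹, which leaves 20.0%. That neighbour kept 21.5% of its starting material and made 78.5% target.

(All runs are simulated for substances that don't exist; the scatter is artificial.)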